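Rings: flavone unit = benzo ring A, pyranone ring C, anisole ring B (C1'–C6'); flavanone unit = benzo ring D, dihydropyranone ring E (stereocentre C2''), anisyl ring F. MOM = methoxymethyl.
Last disconnection: the C2–C1' bond between ring C and ring B, taken together with the O1–C2 bond of ring C. This gives an aryl bromide (rings B, D, E, F complete, Br on C1') and a symmetric 2,4,6-tris(MOM-oxy)phenyl ethynyl ketone whose terminal alkyne carbon is C2.
Enabling feature: ring A is a phloroglucinol ring (O1 on C8a, OH on C5 and C7, acyl carbon C4 on C4a), so before ring C exists the two oxygens ortho to C4a are equivalent and either one closes onto C2 to the same 5,7-dihydroxychromone; C1' is para to the ring B methoxy group and has no ortho substituent.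
The bromide comes from 5,7-dihydroxychromone: iodination of C6'' ortho to the free 5''-OH, Suzuki coupling C6''–C3' to ring B, then enantioselective conjugate addition of ring F to C2''.
Ring order: A and D/E are bought; B is joined to D (step 4); F is added and E saturated with its stereocentre (step 5); C is closed last (step 9), as all MOM groups are removed.

Key step: step 9

Remark: 5,7-dihydroxychromone is taken as a purchasable starting material, and the C3'–C6'' biaryl axis, for which the target notation gives no configuration, is taken as freely rotating.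

Step 1
Reactants: 1 5,7-dihydroxy-4H-chromen-4-one
Product: 2 5-hydroxy-7-(methoxymethoxy)-4H-chromen-4-one
Conditions: MOMCl (1.1 equiv), K2CO3, acetone, 0 °C to rt
Reagents that add atoms: chloromethyl methyl ether (MOMCl), COCCl
Why: Williamson ether formation should take place only at the 7-OH, the more acidic phenol, because the 5-OH is held in a hydrogen bond to the C4 carbonyl.

Step 2
Reactants: 2 5-hydroxy-7-(methoxymethoxy)-4H-chromen-4-one
Product: 3 5-hydroxy-6-iodo-7-(methoxymethoxy)-4H-chromen-4-one
Conditions: [BnNMe3][ICl2] (1.05 equiv), CaCO3, CH2Cl2–MeOH, rt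
Reagents that add atoms: benzyltrimethylammonium dichloroiodate, C[N+](C)(C)Cc1ccccc1.Cl[I-]Cl
Why: Electrophilic aromatic iodination of a 5-hydroxy-7-alkoxy benzopyranone with this reagent is expected to go ortho to the free, chelated 5-OH (C6, the later C6'') and not to C8, and CaCO3 takes up the HCl so that the MOM ether is kept.

Step 3
Reactants: 3 5-hydroxy-6-iodo-7-(methoxymethoxy)-4H-chromen-4-one
Product: 4 6-iodo-5,7-bis(methoxymethoxy)-4H-chromen-4-one
Conditions: MOMCl (2 equiv), Cs2CO3, DMF, 0 °C to 40 °C
Reagents that add atoms: chloromethyl methyl ether (MOMCl), COCCl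
Why: Williamson ether formation at the chelated 5-OH, flanked by the carbonyl and the iodine, should succeed through the reactive caesium phenoxide in DMF, without touching the C–I bond or the pyranone.

Step 4
Reactants: 4 6-iodo-5,7-bis(methoxymethoxy)-4H-chromen-4-one; 5 (5-bromo-2-methoxyphenyl)boronic acid
Product: 6 6-(5-bromo-2-methoxyphenyl)-5,7-bis(methoxymethoxy)-4H-chromen-4-one
Conditions: Pd(PPh3)4 (5 mol %), Na2CO3, DME–H2O, 75 °C
Reagents that add atoms: none
Why: Suzuki–Miyaura coupling: zerovalent palladium should insert into the C–I bond of 4 far faster than into the electron-rich C–Br bond of 5 or 6, so the C6''–C3' biaryl bond forms and the bromide stays as the handle for step 9.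

Step 5
Reactants: 6 6-(5-bromo-2-methoxyphenyl)-5,7-bis(methoxymethoxy)-4H-chromen-4-one; 7 (4-methoxyphenyl)boronic acid
Product: 8 (2S)-6-(5-bromo-2-methoxyphenyl)-2-(4-methoxyphenyl)-5,7-bis(methoxymethoxy)-2,3-dihydro-4H-chromen-4-one
Conditions: Pd(OCOCF3)2 (10 mol %), (R)-4-tert-butyl-2-(pyridin-2-yl)-4,5-dihydrooxazole ((R)-t-BuPyOx, 12 mol %), NH4PF6 (30 mol %), H2O (5 equiv), ClCH2CH2Cl, 60 °C
Reagents that add atoms: none
Why: Enantioselective conjugate addition of an arylboronic acid to a chromone under a cationic palladium–pyridine-oxazoline catalyst (aryl migration to C2'', then protonation of the palladium enolate by water): the tert-butyl group of the ligand blocks one face of the bound enone, and the (R)-ligand is chosen because the (S)-ligand delivers aryl groups to the opposite face of cyclic enones, so the 2S centre is expected (sense to be confirmed on the first batch), while the aryl bromide is left alone by the divalent palladium cycle.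

Step 6
Reactants: 9 2,4,6-trihydroxybenzaldehyde
Product: 10 2,4,6-tris(methoxymethoxy)benzaldehyde
Conditions: MOMCl (4 equiv), Cs2CO3, DMF, 0 °C to rt
Reagents that add atoms: chloromethyl methyl ether (MOMCl), COCCl
Why: Exhaustive Williamson ether formation, in which caesium carbonate in DMF should also alkylate the two phenols that are hydrogen-bonded to the aldehyde.

Step 7
Reactants: 10 2,4,6-tris(methoxymethoxy)benzaldehyde; 11 ethynylmagnesium bromide
Product: 13 1-[2,4,6-tris(methoxymethoxy)phenyl]prop-2-yn-1-ol (racemate), via bromomagnesium alkoxide 12 (not isolated)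
Conditions: THF, 0 °C; then H2O
Reagents that add atoms: none
Why: Grignard 1,2-addition to the aldehyde; the new carbinol centre forms as a racemate, which does not matter because step 8 removes it.

Step 8
Reactants: 13 1-[2,4,6-tris(methoxymethoxy)phenyl]prop-2-yn-1-ol (racemate)
Product: 14 1-[2,4,6-tris(methoxymethoxy)phenyl]prop-2-yn-1-one
Conditions: activated MnO2 (10 equiv), CH2Cl2, rt
Reagents that add atoms: none
Why: MnO2 oxidation of a benzylic and propargylic alcohol under neutral, heterogeneous conditions should give the terminal ynone without harm to the MOM acetals.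

Step 9
Reactants: 14 1-[2,4,6-tris(methoxymethoxy)phenyl]prop-2-yn-1-one; 8 (2S)-6-(5-bromo-2-methoxyphenyl)-2-(4-methoxyphenyl)-5,7-bis(methoxymethoxy)-2,3-dihydro-4H-chromen-4-one
Product: 18 (2S)-5,7-dihydroxy-6-[5-(5,7-dihydroxy-4-oxo-4H-chromen-2-yl)-2-methoxyphenyl]-2-(4-methoxyphenyl)-2,3-dihydro-4H-chromen-4-one, via zinc acetylide 15 (not isolated), via coupled ynone 16 (not isolated), via pentahydroxy ynone 17 (not isolated)
Conditions: 14 (1.3 equiv), TMPZnCl·LiCl (1.25 equiv), THF, 0 °C; then 8 (1.0 equiv), Pd(OAc)2 (4 mol %), SPhos (8 mol %), 40 °C; then MeOH, 3 M HCl, 45 °C (one pot)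
Reagents that add atoms: none
Why: TMPZnCl·LiCl removes only the alkyne proton of 14 (the ketone has no alpha hydrogen and the base is spent before 8 is added), and the zinc acetylide 15 enters a Negishi alkynylation: zerovalent palladium inserts into the unhindered C1'–Br bond of 8, the alkynyl group passes from zinc to palladium and reductive elimination forms the C2–C1' bond without added base, so the base-labile centre C2'' is not exposed to retro-oxa-Michael opening. The closest known reactions are the palladium-catalysed coupling of zinc acetylides of propiolate esters with aryl halides and the acid-promoted cyclisation of 2-hydroxyaryl ynones to flavones. Methanolic HCl then cleaves all five MOM acetals of 16 (as dimethoxymethane) to give 17, in which a phenol ortho to the ynone adds to the protonated ynone at its beta carbon C2, so that ring C closes in the 6-endo-dig mode (O1–C2). No new stereocentre is formed, and the 2S centre from step 5 should be carried through because neither the organozinc stage nor the acid stage opens ring E. The selectivity needed is 6-endo (flavone) over 5-exo (aurone) closure, secured by the conjugate-addition polarity of the ynone under protic acid, while the choice between the two ortho phenols is void because ring A is symmetric about the C4a–C7 axis. In one operation the step should thus supply the fragment union, ring C and the four free phenols of the target from an acyclic, achiral three-carbon unit.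

Compound list
1 | 5,7-dihydroxy-4H-chromen-4-one | O=c1ccoc2cc(O)cc(O)c12 | starting material
2 | 5-hydroxy-7-(methoxymethoxy)-4H-chromen-4-one | O=c1ccoc2cc(OCOC)cc(O)c12 | intermediate
3 | 5-hydroxy-6-iodo-7-(methoxymethoxy)-4H-chromen-4-one | O=c1ccoc2cc(OCOC)c(I)c(O)c12 | intermediate
4 | 6-iodo-5,7-bis(methoxymethoxy)-4H-chromen-4-one | O=c1ccoc2cc(OCOC)c(I)c(OCOC)c12 | intermediate
5 | (5-bromo-2-methoxyphenyl)boronic acid | COc1ccc(Br)cc1B(O)O | starting material
6 | 6-(5-bromo-2-methoxyphenyl)-5,7-bis(methoxymethoxy)-4H-chromen-4-one | O=c1ccoc2cc(OCOC)c(-c3cc(Br)ccc3OC)c(OCOC)c12 | intermediate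
7 | (4-methoxyphenyl)boronic acid | COc1ccc(B(O)O)cc1 | starting material
8 | (2S)-6-(5-bromo-2-methoxyphenyl)-2-(4-methoxyphenyl)-5,7-bis(methoxymethoxy)-2,3-dihydro-4H-chromen-4-one | COc1ccc([C@@H]2CC(=O)c3c(cc(OCOC)c(-c4cc(Br)ccc4OC)c3OCOC)O2)cc1 | intermediate
9 | 2,4,6-trihydroxybenzaldehyde | O=Cc1c(O)cc(O)cc1O | starting material
10 | 2,4,6-tris(methoxymethoxy)benzaldehyde | O=Cc1c(OCOC)cc(OCOC)cc1OCOC | intermediate
11 | ethynylmagnesium bromide | C#C[Mg]Br | starting material
12 | bromomagnesium 1-[2,4,6-tris(methoxymethoxy)phenyl]prop-2-yn-1-olate | C#CC(O[Mg]Br)c1c(OCOC)cc(OCOC)cc1OCOC | intermediate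
13 | 1-[2,4,6-tris(methoxymethoxy)phenyl]prop-2-yn-1-ol (racemate) | C#CC(O)c1c(OCOC)cc(OCOC)cc1OCOC | intermediate
14 | 1-[2,4,6-tris(methoxymethoxy)phenyl]prop-2-yn-1-one | C#CC(=O)c1c(OCOC)cc(OCOC)cc1OCOC | intermediate
15 | chloro{3-oxo-3-[2,4,6-tris(methoxymethoxy)phenyl]prop-1-yn-1-yl}zinc (LiCl complex) | Cl[Zn]C#CC(=O)c1c(OCOC)cc(OCOC)cc1OCOC | intermediate
16 | (2S)-2-(4-methoxyphenyl)-6-(2-methoxy-5-{3-oxo-3-[2,4,6-tris(methoxymethoxy)phenyl]prop-1-yn-1-yl}phenyl)-5,7-bis(methoxymethoxy)-2,3-dihydro-4H-chromen-4-one | COc1ccc([C@@H]2CC(=O)c3c(cc(OCOC)c(-c4cc(C#CC(=O)c5c(OCOC)cc(OCOC)cc5OCOC)ccc4OC)c3OCOC)O2)cc1 | intermediate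
17 | (2S)-5,7-dihydroxy-6-{2-methoxy-5-[3-oxo-3-(2,4,6-trihydroxyphenyl)prop-1-yn-1-yl]phenyl}-2-(4-methoxyphenyl)-2,3-dihydro-4H-chromen-4-one | COc1ccc([C@@H]2CC(=O)c3c(cc(O)c(-c4cc(C#CC(=O)c5c(O)cc(O)cc5O)ccc4OC)c3O)O2)cc1 | intermediate
18 | (2S)-5,7-dihydroxy-6-[5-(5,7-dihydroxy-4-oxo-4H-chromen-2-yl)-2-methoxyphenyl]-2-(4-methoxyphenyl)-2,3-dihydro-4H-chromen-4-one | COc1ccc([C@@H]2CC(=O)c3c(cc(O)c(-c4cc(-c5cc(=O)c6c(O)cc(O)cc6o5)ccc4OC)c3O)O2)cc1 | target

Total step count: 9. Longest linear sequence: 6 steps (steps 1 to 5, then step 9); the second branch is steps 6 to 8, then step 9.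

Steps most likely to fail

Step 9. The cross-coupling may stall through slow transfer or oligomerisation of the electron-poor zinc acetylide. Ring closure under acid in the presence of metal residues may leak into the 5-exo mode, and slow enolisation of ring E by the organozinc could erode the stereocentre. The fallback uses known chemistry, sets out from 8 (with 1 as second starting point) and returns at 18; ring C is then taken ready-made instead of being closed. 5,7-Dihydroxychromone 1 is alkylated twice (MOMCl, Cs2CO3, DMF) to 5,7-bis(methoxymethoxy)-4H-chromen-4-one F1. TMPZnCl·LiCl in THF metalates its C2–H, the position next to the ring oxygen, to chloro[5,7-bis(methoxymethoxy)-4-oxo-4H-chromen-2-yl]zinc F2. Negishi coupling of this with bromide 8 (Pd(OAc)2, SPhos, THF, 40 °C) should give (2S)-6-{5-[5,7-bis(methoxymethoxy)-4-oxo-4H-chromen-2-yl]-2-methoxyphenyl}-2-(4-methoxyphenyl)-5,7-bis(methoxymethoxy)-2,3-dihydro-4H-chromen-4-one F3. 3 M HCl in MeOH at 45 °C then removes the four MOM groups and gives 18.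

Step 5. Facial selectivity or conversion may be poor at this electron-rich, 5,6,7-trisubstituted chromone, and the 5-O-MOM group may be lost in the weakly acidic medium. The fallback is the chalcone route with resolution; it sets out from 6 and returns at 8. Aqueous NaOH in EtOH opens ring E of 6 at C2'' and expels that carbon as formate, giving 1-[3-(5-bromo-2-methoxyphenyl)-6-hydroxy-2,4-bis(methoxymethoxy)phenyl]ethan-1-one F4, whose only free phenol is the one remote from ring B. Claisen–Schmidt condensation with 4-methoxybenzaldehyde (KOH, EtOH) gives (E)-1-[3-(5-bromo-2-methoxyphenyl)-6-hydroxy-2,4-bis(methoxymethoxy)phenyl]-3-(4-methoxyphenyl)prop-2-en-1-one F5. NaOAc in refluxing EtOH closes ring E by oxa-Michael addition of that phenol, which fixes the 6-aryl regiochemistry, to racemic 6-(5-bromo-2-methoxyphenyl)-2-(4-methoxyphenyl)-5,7-bis(methoxymethoxy)-2,3-dihydro-4H-chromen-4-one F6. Chromatography on a chiral stationary phase gives 8, and the unwanted (2R)-6-(5-bromo-2-methoxyphenyl)-2-(4-methoxyphenyl)-5,7-bis(methoxymethoxy)-2,3-dihydro-4H-chromen-4-one F7 is returned to the NaOAc conditions, where it racemises through F5.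

Step 4. Palladium may also insert into the C–Br bonds (oligomer formation) while the di-ortho-substituted iodide reacts slowly, and the aqueous base may open the chromone. The fallback replaces bromine by chlorine, which is inert in the biaryl coupling; it sets out from 4 and returns at 16. Compound 4 is coupled with commercial (5-chloro-2-methoxyphenyl)boronic acid at higher temperature (Pd(PPh3)4, K3PO4, dioxane–H2O, 90 °C) to 6-(5-chloro-2-methoxyphenyl)-5,7-bis(methoxymethoxy)-4H-chromen-4-one F8. The conditions of step 5 then give (2S)-6-(5-chloro-2-methoxyphenyl)-2-(4-methoxyphenyl)-5,7-bis(methoxymethoxy)-2,3-dihydro-4H-chromen-4-one F9. In the first stage of step 9 this chloride is coupled with zinc acetylide 15 under Pd(OAc)2 and XPhos at 60 °C, which rejoins the route at 16.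

Further compounds
F1 | step 9 | 5,7-bis(methoxymethoxy)-4H-chromen-4-one | O=c1ccoc2cc(OCOC)cc(OCOC)c12
F2 | step 9 | chloro[5,7-bis(methoxymethoxy)-4-oxo-4H-chromen-2-yl]zinc | O=c1cc([Zn]Cl)oc2cc(OCOC)cc(OCOC)c12
F3 | step 9 | (2S)-6-{5-[5,7-bis(methoxymethoxy)-4-oxo-4H-chromen-2-yl]-2-methoxyphenyl}-2-(4-methoxyphenyl)-5,7-bis(methoxymethoxy)-2,3-dihydro-4H-chromen-4-one | COc1ccc([C@@H]2CC(=O)c3c(cc(OCOC)c(-c4cc(-c5cc(=O)c6c(OCOC)cc(OCOC)cc6o5)ccc4OC)c3OCOC)O2)cc1
F4 | step 5 | 1-[3-(5-bromo-2-methoxyphenyl)-6-hydroxy-2,4-bis(methoxymethoxy)phenyl]ethan-1-one | CC(=O)c1c(O)cc(OCOC)c(-c2cc(Br)ccc2OC)c1OCOC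
F5 | step 5 | (E)-1-[3-(5-bromo-2-methoxyphenyl)-6-hydroxy-2,4-bis(methoxymethoxy)phenyl]-3-(4-methoxyphenyl)prop-2-en-1-one | COc1ccc(/C=C/C(=O)c2c(O)cc(OCOC)c(-c3cc(Br)ccc3OC)c2OCOC)cc1
F6 | step 5 | racemic 6-(5-bromo-2-methoxyphenyl)-2-(4-methoxyphenyl)-5,7-bis(methoxymethoxy)-2,3-dihydro-4H-chromen-4-one | COc1ccc(C2CC(=O)c3c(cc(OCOC)c(-c4cc(Br)ccc4OC)c3OCOC)O2)cc1
F7 | step 5 | (2R)-6-(5-bromo-2-methoxyphenyl)-2-(4-methoxyphenyl)-5,7-bis(methoxymethoxy)-2,3-dihydro-4H-chromen-4-one | COc1ccc([C@H]2CC(=O)c3c(cc(OCOC)c(-c4cc(Br)ccc4OC)c3OCOC)O2)cc1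
F8 | step 4 | 6-(5-chloro-2-methoxyphenyl)-5,7-bis(methoxymethoxy)-4H-chromen-4-one | O=c1ccoc2cc(OCOC)c(-c3cc(Cl)ccc3OC)c(OCOC)c12
F9 | step 4 | (2S)-6-(5-chloro-2-methoxyphenyl)-2-(4-methoxyphenyl)-5,7-bis(methoxymethoxy)-2,3-dihydro-4H-chromen-4-one | COc1ccc([C@@H]2CC(=O)c3c(cc(OCOC)c(-c4cc(Cl)ccc4OC)c3OCOC)O2)cc1
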